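(The readings are calculated with constants of no real substance.)

If the protic impurity destroys starting material one for one, then two flasks with the same protic impurity but different charges of starting material lose different shares of it, and that small correction can be computed by itself.

| flask | starting material | protic impurity | remark | time |
|---|---|---|---|---|
| zeta | 0.10 M | 5 mM | the very flask that is asked about, followed so far |  |
| beta | 0.050 M | 5 mM | run made earlier |  |
| flask | 0.10 M | 5.00 mM |  | 12 min |

| run | time / min | isomer of the product A / % | target / % |
|---|---|---|---|
| zeta | 0.167 | 1.7 | 19.4 |
| zeta | 0.500 | 9.7 | 27.3 |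
| zeta | 0.833 | 18.4 | 27.1 |
| zeta | 1.33 | 28.5 | 26.3 |
| zeta | 2.00 | 37.7 | 25.8 |
| zeta | 2.50 | 43.0 | 25.1 |
| beta | 2.00 | 35.7 | 24.1 |
| beta | 4.00 | 50.8 | 20.3 |
| beta | 6.00 | 57.9 | 17.5 |
| beta | 8.00 | 60.9 | 15.5 |
| beta | 10.0 | 64.6 | 14.4 |
| beta | 12.0 | 65.0 | 13.7 |

(readings scatter by 0.5 percentage points)

* ratio of isomer of the product A to target at 1.5 s
* ratio of isomer of the product A to target at 30 s
* ratio of isomer of the product A to target at 12 min
* which of isomer of the product A and target there is more of at 12 min

- the numbers in the tables scatter with a standard deviation of 0.5 percentage points

Does the charge change the ratio c(isomer of the product A)/c(target)? Hardly. At 2.00 min it reads 1.46 in the zeta run and 1.48 in the beta run, with twice the starting material in zeta.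

Then why are the zeta percentages higher? At that time zeta reads more isomer of the product A than beta, by a factor of 1.06, and target by 1.07.

Your reckoning? I carry the surviving share, the part of the charge left once the protic impurity, here the limiting reagent, has taken one starting material each. It is 95.0% for zeta and 90.0% for beta, so their quotient is 1.06, close to both readings.

But zeta stops at 2.50 min. What reaches 12 min? The beta readings at that time, scaled: isomer of the product A 68.6%, target 14.5%. A common factor cancels in a ratio, so mine stays at 4.74.

The forecast says 0.012 (0.005 to 0.025) at 1.5 s, 0.35 (0.32 to 0.39) at 30 s, and 5 (4 to 6.5) at 12 min, with isomer of the product A ahead, on the ground that “the ratio barely depends on concentration”. My ratio at 12 min is lower than its 5, inside its range.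

The flask gives 0.0123, 0.358 and 4.70, each inside the forecast's range, with isomer of the product A ahead at 68.3% against 14.5% of target.

    target ⇌ isomer of the product A (K = 5.20, k = 0.00620 s⁻¹)
    starting material ⇌ other conformer (K = 2.20, k = 0.0280 s⁻¹)
    starting material + protic impurity → quenched substrate (k = 17.0 M⁻¹ s⁻¹)
    other conformer → isomer of the product A (k = 0.0110 s⁻¹)
    target ⇌ isomer of the product B (K = 0.830, k = 0.0320 s⁻¹)
    starting material → target (k = 0.0320 s⁻¹)

The flask's quenched substrate stands at 5.00% at 12.0 min, and the charge minus the surviving share is 5.00%. The neighbouring flask, charged with 0.025 M of starting material and the same protic impurity, has a surviving share of 80.0%. Scaling the beta readings at 12.0 min by it gives 57.8% isomer of the product A and 12.2% target. That neighbouring flask gives 57.5% and 12.2% at 12.0 min, a ratio of 4.70, and 20.0% quenched substrate.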